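**Assumption:** atoms carry eudesmane numbers (ring A = C1–C5, C10; ring B = C5–C10; C14 = angular methyl, C15 = methyl on C4). Pent-4-ynal and (3S)-3-methylpentanoic acid are taken as commercial. The sense of the CBS step is assigned by the usual model, not from a reported case on this substrate.

## Retrosynthetic overview

1. The acrylic acid is unmasked last from a C7 ethynyl group (Markovnikov hydrocarboxylation); the C9 ester comes from equatorial hydride delivery to a C9 ketone with acylation in the same flask.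
2. C7–C11: axial conjugate alkynylation of a ring B enone (C9=O, C7=C8), trans to the angular methyl.
3. C4–O: hydrogen-atom-transfer hydration of a 4(15)-methylene on the trans-decalin.
4. Key C4–C5 bond: a stannyl-vinyl radical closes ring A onto the N-aziridinylimine of the C5 ketone; loss of N2 leaves a C5 radical whose H capture sets the trans ring fusion.
5. Ring order: ring B is bought as cyclohexane-1,3-dione (C10 made quaternary, then fixed by CBS desymmetrisation); ring A is closed second by the radical step.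

## Route

Step 1
Reactants: 1 cyclohexane-1,3-dione, 2 pent-4-ynal
Product: 4 2-(pent-4-yn-1-yl)cyclohexane-1,3-dione, via alkylidene dione 3 (not isolated)
Conditions: L-proline (20 mol%), Hantzsch ester (diethyl 2,6-dimethyl-1,4-dihydropyridine-3,5-dicarboxylate), CH2Cl2, 25 °C
Reagents that add atoms: none
Why: Ramachary reductive alkylation: proline-catalysed Knoevenagel condensation gives the alkylidene dione, which the Hantzsch ester reduces by conjugate hydride transfer before a second dione can add, so clean C-monoalkylation results; no stereocentre is formed.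

Step 2
Reactants: 4 2-(pent-4-yn-1-yl)cyclohexane-1,3-dione
Product: 5 2-methyl-2-(pent-4-yn-1-yl)cyclohexane-1,3-dione
Conditions: MeI, K2CO3, acetone, 56 °C
Reagents that add atoms: iodomethane, CI
Why: Enolate C-alkylation of the stabilised 2-alkyl-1,3-dione with the soft electrophile MeI creates the prochiral quaternary carbon (future C10 with C14); the O-methyl enol ether by-product is removed by chromatography.

Step 3
Reactants: 5 2-methyl-2-(pent-4-yn-1-yl)cyclohexane-1,3-dione
Product: 6 (2R,3R)-3-hydroxy-2-methyl-2-(pent-4-yn-1-yl)cyclohexan-1-one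
Conditions: (S)-Me-CBS oxazaborolidine (20 mol%), catecholborane (1.1 equiv), toluene, −78 °C; aq. NaOH work-up
Reagents that add atoms: none
Why: Corey–Bakshi–Shibata reduction desymmetrises the dione: the (S)-catalyst gives the (R)-carbinol and hydride enters anti to the larger pentynyl group, so one enantiotopic carbonyl reacts and the quaternary centre (C10) is fixed; catecholborane at −78 °C leaves the alkyne alone, and the minor trans diastereomer is removed by chromatography so that the enantiomeric purity at C10 equals the catalyst's face selectivity.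

Step 4
Reactants: 6 (2R,3R)-3-hydroxy-2-methyl-2-(pent-4-yn-1-yl)cyclohexan-1-one
Product: 7 (1R,2S)-2-methyl-2-(pent-4-yn-1-yl)-3-[(2-phenylaziridin-1-yl)imino]cyclohexan-1-ol
Conditions: 1-amino-2-phenylaziridinium acetate, EtOH, 0 °C to 25 °C
Reagents that add atoms: 1-amino-2-phenylaziridinium acetate, CC(=O)[O-].[NH3+]N1CC1c1ccccc1
Why: Hydrazone-type condensation at the remaining (C5) ketone under weakly acidic conditions, which do not trigger retro-aldol of the β-hydroxy ketone, installs a C=N group that can act first as radical acceptor and then as radical donor at the same carbon.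

Step 5 (key step)
Reactants: 7 (1R,2S)-2-methyl-2-(pent-4-yn-1-yl)-3-[(2-phenylaziridin-1-yl)imino]cyclohexan-1-ol
Product: 9 (1R,4aS,8aS)-8a-methyl-5-methylidenedecahydronaphthalen-1-ol, via vinylstannane 8 (not isolated)
Conditions: Bu3SnH (1.5 equiv, syringe pump), azobisisobutyronitrile (0.2 equiv), benzene (0.01 M), 80 °C; then HCl (1 M in Et2O), CH2Cl2, 0 °C
Reagents that add atoms: none
Why: Proposed new method: Bu3Sn• adds to the alkyne terminus and the vinyl radical closes ring A by 6-exo attack on the C=N carbon (C4–C5 bond); the aminyl radical then fragments with loss of styrene and N2 (closest known reactions: Kim's radical cyclization onto N-aziridinylimines and Stork's stannyl-vinyl radical cyclization), and the resulting C5 allyl radical takes H from Bu3SnH on the α face, away from the adjacent angular methyl, to give the trans ring fusion; any allylstannane formed by H capture at C15 is protonated at C5 on the same face, and HCl removes tin to leave the exocyclic methylene.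

Step 6
Reactants: 9 (1R,4aS,8aS)-8a-methyl-5-methylidenedecahydronaphthalen-1-ol
Product: 11 (1R,4aR,5R,8aS)-5,8a-dimethyldecahydronaphthalene-1,5-diol, via hydroperoxide 10 (not isolated)
Conditions: Co(acac)2 (20 mol%), PhSiH3, O2 (1 atm), THF, 25 °C; then PPh3
Reagents that add atoms: dioxygen, O=O
Why: Mukaiyama hydration (metal-hydride hydrogen atom transfer): H• adds to C15 and the planar tertiary C4 radical is trapped by O2 on the equatorial α face, because the β face is blocked by the syn-axial angular methyl, which sets C4 with OH equatorial and methyl axial; PPh3 reduces the hydroperoxide.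

Step 7
Reactants: 11 (1R,4aR,5R,8aS)-5,8a-dimethyldecahydronaphthalene-1,5-diol
Product: 13 (4aR,5R,8aS)-5-hydroxy-5,8a-dimethyl-4a,5,6,7,8,8a-hexahydronaphthalen-1(4H)-one, via saturated ketone 12 (not isolated)
Conditions: 2-iodoxybenzoic acid (3.5 equiv), DMSO, 25 °C then 75 °C
Reagents that add atoms: none
Why: IBX oxidises the secondary alcohol and then dehydrogenates the ketone (Nicolaou IBX dehydrogenation) toward C8, the only enolisable side since C10 is quaternary; the tertiary alcohol is inert and no stereocentre is touched.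

Step 8
Reactants: 13 (4aR,5R,8aS)-5-hydroxy-5,8a-dimethyl-4a,5,6,7,8,8a-hexahydronaphthalen-1(4H)-one, 14 ethynyltrimethylsilane
Product: 16 (3R,4aR,5R,8aS)-3-ethynyl-5-hydroxy-5,8a-dimethyloctahydronaphthalen-1(2H)-one, via silylalkyne ketone 15 (not isolated)
Conditions: 14, n-BuLi, Et2O, −78 °C; Me2AlCl, 0 °C; then 13, Ni(acac)2 (10 mol%), i-Bu2AlH (10 mol%), Et2O, −5 °C; then K2CO3, MeOH, 25 °C
Reagents that add atoms: none
Why: Ni-catalysed conjugate addition of the alkynylalane (Schwartz–Hansen alkynylation) to the s-trans enone proceeds by axial attack on the α face, anti to the angular methyl through a chair-like enolate, which places the slim ethynyl group axial at C7; K2CO3/MeOH then cleaves the C–Si bond.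

Step 9
Reactants: 16 (3R,4aR,5R,8aS)-3-ethynyl-5-hydroxy-5,8a-dimethyloctahydronaphthalen-1(2H)-one, 17 (3S)-3-methylpentanoic acid
Product: 20 (1R,3R,4aR,5R,8aS)-3-ethynyl-5-hydroxy-5,8a-dimethyldecahydronaphthalen-1-yl (3S)-3-methylpentanoate, via acyl chloride 18 (not isolated), via lithium alkoxide 19 (not isolated)
Conditions: 17, (COCl)2, DMF (cat.), CH2Cl2, 25 °C, then evaporate; 16, LiBH(s-Bu)3 (1.05 equiv), THF, −78 °C; then 18, 4-(dimethylamino)pyridine, −78 °C to 25 °C
Reagents that add atoms: none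
Why: The bulky borohydride attacks the C9 ketone from the equatorial direction (axial attack is blocked by the 1,3-diaxial ethynyl group, and 3-oxo-4,4-dimethyl triterpenoids behave the same way), giving the axial 9α-alkoxide cis to the ethynyl group, which is acylated in the same flask (reductive acylation) while the hindered tertiary alcohol stays free.

Step 10
Reactants: 20 (1R,3R,4aR,5R,8aS)-3-ethynyl-5-hydroxy-5,8a-dimethyldecahydronaphthalen-1-yl (3S)-3-methylpentanoate
Product: 21 2-[(2R,4R,4aS,8R,8aR)-8-hydroxy-4a,8-dimethyl-4-{[(3S)-3-methylpentanoyl]oxy}decahydronaphthalen-2-yl]prop-2-enoic acid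
Conditions: Pd(OAc)2 (5 mol%), 4,5-bis(diphenylphosphino)-9,9-dimethylxanthene (10 mol%), HCO2H, Ac2O (20 mol%), toluene, 80 °C
Reagents that add atoms: formic acid, OC=O
Why: Pd-catalysed Markovnikov hydrocarboxylation of the terminal alkyne with formic acid as CO and water source (Pd–H adds with Pd on the internal carbon, CO inserts, the acyl group is released as the acid) gives the 2-substituted acrylic acid directly, with no protecting group and no change at the stereocentres.

## Compound list

1 | cyclohexane-1,3-dione | O=C1CCCC(=O)C1 | starting material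
2 | pent-4-ynal | C#CCCC=O | starting material
3 | 2-(pent-4-yn-1-ylidene)cyclohexane-1,3-dione | O=C1CCCC(=O)C1=CCCC#C | intermediate (not isolated)
4 | 2-(pent-4-yn-1-yl)cyclohexane-1,3-dione | O=C1CCCC(=O)C1CCCC#C | intermediate
5 | 2-methyl-2-(pent-4-yn-1-yl)cyclohexane-1,3-dione | CC1(CCCC#C)C(=O)CCCC1=O | intermediate
6 | (2R,3R)-3-hydroxy-2-methyl-2-(pent-4-yn-1-yl)cyclohexan-1-one | C1CC(=O)[C@](C)(CCCC#C)[C@H](O)C1 | intermediate
7 | (1R,2S)-2-methyl-2-(pent-4-yn-1-yl)-3-[(2-phenylaziridin-1-yl)imino]cyclohexan-1-ol (aziridine carbon and C=N geometry unspecified) | C1CC(=NN2CC2c2ccccc2)[C@](C)(CCCC#C)[C@H](O)C1 | intermediate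
8 | (1R,4aR,8aS)-8a-methyl-5-[(tributylstannyl)methylidene]decahydronaphthalen-1-ol | C1C[C@@H]2[C@](C)(CCCC2=C[Sn](CCCC)(CCCC)CCCC)[C@H](O)C1 | intermediate (not isolated)
9 | (1R,4aS,8aS)-8a-methyl-5-methylidenedecahydronaphthalen-1-ol | C1C[C@@H]2[C@](C)(CCCC2=C)[C@H](O)C1 | intermediate
10 | (1R,4aR,5R,8aS)-5-hydroperoxy-5,8a-dimethyldecahydronaphthalen-1-ol | C1C[C@@H]2[C@](C)(CCC[C@@]2(C)OO)[C@H](O)C1 | intermediate (not isolated)
11 | (1R,4aR,5R,8aS)-5,8a-dimethyldecahydronaphthalene-1,5-diol | C1C[C@@H]2[C@](C)(CCC[C@@]2(C)O)[C@H](O)C1 | intermediate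
12 | (4aR,5R,8aS)-5-hydroxy-5,8a-dimethyloctahydronaphthalen-1(2H)-one | C1C[C@@H]2[C@](C)(CCC[C@@]2(C)O)C(=O)C1 | intermediate (not isolated)
13 | (4aR,5R,8aS)-5-hydroxy-5,8a-dimethyl-4a,5,6,7,8,8a-hexahydronaphthalen-1(4H)-one | O=C1C=CC[C@@H]2[C@]1(C)CCC[C@@]2(C)O | intermediate
14 | ethynyltrimethylsilane | C#C[Si](C)(C)C | starting material
15 | (3R,4aR,5R,8aS)-5-hydroxy-5,8a-dimethyl-3-[(trimethylsilyl)ethynyl]octahydronaphthalen-1(2H)-one | C[Si](C)(C)C#C[C@@H]1C[C@@H]2[C@](C)(CCC[C@@]2(C)O)C(=O)C1 | intermediate (not isolated)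
16 | (3R,4aR,5R,8aS)-3-ethynyl-5-hydroxy-5,8a-dimethyloctahydronaphthalen-1(2H)-one | C#C[C@@H]1C[C@@H]2[C@](C)(CCC[C@@]2(C)O)C(=O)C1 | intermediate
17 | (3S)-3-methylpentanoic acid | CC[C@H](C)CC(=O)O | starting material
18 | (3S)-3-methylpentanoyl chloride | CC[C@H](C)CC(=O)Cl | intermediate (not isolated)
19 | lithium (1R,3R,4aR,5R,8aS)-3-ethynyl-5-hydroxy-5,8a-dimethyldecahydronaphthalen-1-olate | C#C[C@@H]1C[C@@H]2[C@](C)(CCC[C@@]2(C)O)[C@H]([O-])C1.[Li+] | intermediate (not isolated)
20 | (1R,3R,4aR,5R,8aS)-3-ethynyl-5-hydroxy-5,8a-dimethyldecahydronaphthalen-1-yl (3S)-3-methylpentanoate | C#C[C@@H]1C[C@@H]2[C@](C)(CCC[C@@]2(C)O)[C@H](OC(=O)C[C@@H](C)CC)C1 | intermediate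
21 | 2-[(2R,4R,4aS,8R,8aR)-8-hydroxy-4a,8-dimethyl-4-{[(3S)-3-methylpentanoyl]oxy}decahydronaphthalen-2-yl]prop-2-enoic acid | C=C(C(=O)O)[C@@H]1C[C@@H]2[C@](C)(CCC[C@@]2(C)O)[C@H](OC(=O)C[C@@H](C)CC)C1 | target

## Step count and risks

Total steps: 10. Longest linear sequence: 10 (1 to 21; acid 17 is activated in the flask of step 9).

**Step 5 (radical ring closure and ring-fusion hydrogen).** The vinyl radical may be reduced before it cyclises, or the C5 radical may take H on the β face and give the cis-decalin. The fallback sets out from 6 and returns at 11. The alkyne of 6 is hydrated ((Ph3P)AuNTf2, aqueous dioxane) to the methyl ketone (2R,3R)-3-hydroxy-2-methyl-2-(4-oxopentyl)cyclohexan-1-one F1. Ring A is then closed by intramolecular McMurry coupling (TiCl3, Zn(Cu), DME, reflux) to the tetrasubstituted alkene (1R,8aS)-5,8a-dimethyl-1,2,3,4,6,7,8,8a-octahydronaphthalen-1-ol F2. Hydroboration–oxidation (BH3·THF; NaOH, H2O2) adds H and OH syn from the α face, away from the angular methyl, with boron on the less hindered C4, and gives diol 11 directly.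

**Step 10 (hydrocarboxylation).** Formic acid at 80 °C may dehydrate or formylate the tertiary alcohol, and the hindered axial alkyne may react slowly or with poor branch selectivity. The fallback sets out from 13 and returns at 21. Isopropenylmagnesium bromide with CuBr·SMe2 and Me3SiCl (THF, −78 °C) adds axially to give (3R,4aR,5R,8aS)-5-hydroxy-5,8a-dimethyl-3-(prop-1-en-2-yl)octahydronaphthalen-1(2H)-one F3. Reduction with LiBH(s-Bu)3 and acylation with 18, as in step 9, give (1R,3R,4aR,5R,8aS)-5-hydroxy-5,8a-dimethyl-3-(prop-1-en-2-yl)decahydronaphthalen-1-yl (3S)-3-methylpentanoate F4. SeO2 in aqueous dioxane at 80 °C oxidises the allylic methyl to the enal (1R,3R,4aR,5R,8aS)-5-hydroxy-5,8a-dimethyl-3-(3-oxoprop-1-en-2-yl)decahydronaphthalen-1-yl (3S)-3-methylpentanoate F5. Pinnick oxidation (NaClO2, NaH2PO4, 2-methylbut-2-ene, t-BuOH/H2O) gives 21.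

**Step 3 (desymmetrisation).** Discrimination of the two carbonyls by methyl versus pentynyl may be incomplete, and the sense is predicted, not demonstrated. The fallback sets out from 5 and returns at 6. NaBH4 (0.3 equiv, MeOH, −20 °C) gives the racemic cis hydroxy ketone rac-(2R,3R)-3-hydroxy-2-methyl-2-(pent-4-yn-1-yl)cyclohexan-1-one F6. Amano lipase PS with vinyl acetate acylates the (3R)-enantiomer to (1R,2R)-2-methyl-3-oxo-2-(pent-4-yn-1-yl)cyclohexyl acetate F7, which is separated from the unreacted (2S,3S)-3-hydroxy-2-methyl-2-(pent-4-yn-1-yl)cyclohexan-1-one F8. K2CO3 in MeOH converts F7 into 6.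

## Further compounds

F1 | step 5 | (2R,3R)-3-hydroxy-2-methyl-2-(4-oxopentyl)cyclohexan-1-one | C1CC(=O)[C@](C)(CCCC(C)=O)[C@H](O)C1
F2 | step 5 | (1R,8aS)-5,8a-dimethyl-1,2,3,4,6,7,8,8a-octahydronaphthalen-1-ol | C1CC2=C(C)CCC[C@]2(C)[C@H](O)C1
F3 | step 10 | (3R,4aR,5R,8aS)-5-hydroxy-5,8a-dimethyl-3-(prop-1-en-2-yl)octahydronaphthalen-1(2H)-one | CC(=C)[C@@H]1C[C@@H]2[C@](C)(CCC[C@@]2(C)O)C(=O)C1
F4 | step 10 | (1R,3R,4aR,5R,8aS)-5-hydroxy-5,8a-dimethyl-3-(prop-1-en-2-yl)decahydronaphthalen-1-yl (3S)-3-methylpentanoate | CC(=C)[C@@H]1C[C@@H]2[C@](C)(CCC[C@@]2(C)O)[C@H](OC(=O)C[C@@H](C)CC)C1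
F5 | step 10 | (1R,3R,4aR,5R,8aS)-5-hydroxy-5,8a-dimethyl-3-(3-oxoprop-1-en-2-yl)decahydronaphthalen-1-yl (3S)-3-methylpentanoate | O=CC(=C)[C@@H]1C[C@@H]2[C@](C)(CCC[C@@]2(C)O)[C@H](OC(=O)C[C@@H](C)CC)C1
F6 | step 3 | rac-(2R,3R)-3-hydroxy-2-methyl-2-(pent-4-yn-1-yl)cyclohexan-1-one (racemate, one enantiomer drawn) | C1CC(=O)[C@](C)(CCCC#C)[C@H](O)C1
F7 | step 3 | (1R,2R)-2-methyl-3-oxo-2-(pent-4-yn-1-yl)cyclohexyl acetate | C1CC(=O)[C@](C)(CCCC#C)[C@H](OC(C)=O)C1
F8 | step 3 | (2S,3S)-3-hydroxy-2-methyl-2-(pent-4-yn-1-yl)cyclohexan-1-one | C1CC(=O)[C@@](C)(CCCC#C)[C@@H](O)C1
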